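## The problem

The target 19 is a chrysin-type flavone: benzo ring A is fused to the γ-pyranone ring C, the phenyl ring B sits at C2, and an N-methylpiperidine ring is joined to C6 through a single C6–C2′ bond. That bond lies between the C5 and C7 hydroxyl groups, so the first task is to place the heterocycle at C6 and not at C8. C2′ (R) is the only stereocentre; nothing else in the molecule can relay chirality to it, so a reagent or catalyst must set it. C2′ is benzylic, alpha to nitrogen and ortho to two phenolic hydroxyl groups. Under acid or heat the C2′–N bond of the free phenols can ionise through an ortho-quinone methide (retro-Mannich path), which would scramble the centre. 5-Hydroxyflavones can also open at the pyranone and reclose on the other ortho oxygen (Wessely–Moser interconversion of 6- and 8-substituted isomers), and C2 of the pyranone accepts nucleophiles. The electron-rich phloroglucinol pattern of ring A is therefore best withheld until the end. This is possible because C5 and C7 are ortho and para to C4a, the carbon that carries the C4 carbonyl group: fluorine atoms at C5 and C7 are activated leaving groups for nucleophilic aromatic substitution, and until they are exchanged for oxygen they keep ring A electron-poor.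

## Retrosynthesis

**19 ⇒ 18.** The two phenolic O–H groups of 19 are traced back to the O–CH2Ar bonds of the bis(4-methoxybenzyl) ether 18. Benzyl ethers would need hydrogenolysis beside a benzylic C–N bond, and methyl ethers would need a boron trihalide at the most sensitive stage. 4-Methoxybenzyl ethers fall to brief acidolysis at or below room temperature. The skeleton is not simplified, but the ortho-hydroxybenzylamine motif then exists only in the final flask. The forward step must trap the benzylic cations before they alkylate C8 and must be short enough that C2′ does not ionise.

**18 ⇒ 15 + 16.** The C5–O and C7–O bonds of 18 are cut, which leads to the 5,7-difluoroflavone 15 and 4-methoxybenzyl alcohol 16. This is the disconnection that carries the plan. An ether-forming nucleophile is preferred to a hydroxide equivalent, because a phenoxide formed in the first substitution would deactivate the ring for the second. Precursor 15 has neither oxygen substituent, so no quinone methide can form and ring A is electron-poor in every earlier step. The forward reaction must substitute twice, through the monoether 17, and leave C2 of the pyranone alone.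

**15 ⇒ 14 ⇒ 11 + 12.** Ring C is opened at O1–C2 to the 1,3-diketone 14, and 14 is cut at C2–C3 into the ortho-hydroxyacetophenone 11 and benzoyl chloride 12. This Baker–Venkataraman logic is preferred to ynone or chalcone routes because it needs only an acetyl group on ring A and a commodity acid chloride. Ring A of 14 has a single hydroxyl group, so ring closure cannot give the 8-substituted isomer. The forward steps are C-acylation of the phenoxide enolate 13 and an acid cyclodehydration.

**11 ⇒ 10 ⇒ 8.** The phenol of 11 is traced to the methyl ether 10 (O–CH3 bond). The acetyl group of 10 is removed at the C4a–C4 bond, which leads through the aryllithium 9 to the arene 8. A Fries rearrangement of an aryl acetate would give the same ketone but would expose a para-hydroxybenzylamine to a hot Lewis acid. Metalation ortho to the ether avoids this and has only one possible site, because the two remaining ring hydrogens of 8 are equivalent and each lies between fluorine and methoxy. A methyl ether is preferred to a silyl ether as the mask of the future O1 because it survives every step up to this point and directs the metalation together with fluorine. It is then cleaved at low temperature with the help of the neighbouring carbonyl group.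

**8 ⇒ 7 ⇒ 6.** The N–CH3 bond of 8 is cut to the secondary amine 7, and the C2′–H bond of 7 is traced to the C=N bond of the cyclic imine 6. The imine is flat at C2′ and its geometry is fixed by the ring, so an asymmetric hydrogenation can set the only stereocentre by catalyst control. An auxiliary-based construction would be more predictable but longer. The methyl group is put on nitrogen before the second metalation so that no N–H competes for base.

**6 ⇒ 4 ⇒ 1 + 2.** The C=N bond of 6 is opened to the amino ketone 5, which is carried as its carbamate 4. The aryl–carbonyl bond of 4 (the future C6–C2′ bond) is cut to the aryllithium 3 and the N-Boc lactam 2. Aryllithium 3 comes from 3,5-difluoroanisole 1 by deprotonation between the two fluorine atoms, the most acidic position. This fixes the regiochemistry of the whole synthesis: the heterocycle is attached to the carbon flanked by both future oxygen positions. Both 1 and 2 are commercial, and the forward reaction asks only for a cold lithiation and a single addition to the lactam carbonyl.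

## Roads not taken

**Alternative 1:** The piperidine is cut at its two C–N bonds, N1′–C2′ and the N1′–C6′ amide bond. The δ-keto acid A1 would be condensed with (S)-phenylglycinol A2, with loss of two molecules of water, to give the bicyclic lactam A3, in which C2′ is stored as an N,O-ketal carbon. Reductive opening of the C–O bond, reduction of the lactam, removal of the phenylethanol residue, N-methylation, debenzylation and construction of ring C would follow.
- Merits: the stereocentre comes from a cheap auxiliary, the intermediate is rigid and can be purified as a single diastereomer, and the sense of induction is well understood. On this point it is better than the chosen plan, whose hydrogenation depends on a catalyst whose sense and level must be found by trial.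
- Weak points: the ketone of A1 is flanked by two methoxy groups and should condense slowly. Removal of the auxiliary means hydrogenolysis of one benzylic C–N bond in the presence of a second, more electron-rich one and of a benzyl ether. The aryl group is trioxygenated from the start, so the C2′–N bond can ionise in every later acidic step. Two methyl ethers remain to be cleaved by a strong Lewis acid at the very end.
- Comparison: the chosen plan sets against the better stereocontrol a shorter sequence with no auxiliary to attach and remove, an electron-poor ring A up to the penultimate step, and the option of upgrading amine 7 by salt crystallisation.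

**Alternative 2:** The piperidine is traced back to a pyridine and the pyridine to its components. The hindered nitrile A4 would be cocyclised with two molecules of acetylene A5 under (C5H5)Co(CO)2 catalysis, forming C2′–C3′, C4′–C5′ and N1′–C6′ in one step to give the 2-arylpyridine A6. N-Methylation and reduction of the pyridinium ring would follow.
- Merits: this is the most convergent construction of the nitrogen ring, from a two-carbon feedstock and a simple nitrile. In ring-building economy it is at least as good as the three steps used here (addition, cyclisation, hydrogenation).
- Weak points: the nitrile is shielded by two ortho methoxy groups, and acetylene must be handled under pressure. The product is flat, so C2′ has to be created afterwards by asymmetric reduction of an N-methyl-2-arylpyridinium ring with a di-ortho-substituted aryl group. That is a harder problem than the reduction of one C=N bond in imine 6. The oxygens again arrive as methyl ethers on an electron-rich ring.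
- Comparison: the chosen plan sets against the convergence a stereocentre that is made in a well-defined single reduction and oxygen functions that are introduced late under mild conditions.

**Alternative 3:** Ring A is cut at C4a–C8a. The open-chain tetraketo ester A7, carried with its 1,3-dicarbonyl units masked until the moment of use, would be folded by Mg(OMe)2 in a Claisen condensation, the C4a methylene carbanion attacking the ester carbonyl, to give the acylphloroglucinol A8.
- Merits: the route is biomimetic and, on paper, the most step-economic. One step forms ring A with all three oxygens and the diketone needed for ring C, no phenol protecting group is used, and the stereocentre would be brought in with the piperidine ring instead of being created.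
- Weak points: poly-β-carbonyl chains are laborious to assemble and aldol folding modes compete with the Claisen mode. In A7 the nitrogen is beta to two ketones, so β-elimination of the carbamate or enolisation toward C2′ threatens both the ring and the configuration. In A8 the acyl-bearing carbon is flanked by two hydroxyl groups, so closure of ring C can go either way and gives 6- and 8-substituted flavones. The free phloroglucinol next to C2′ is the motif the present plan avoids.
- Comparison: the chosen plan is longer on paper but each step has a single regiochemical outcome, since ring A of 14 has only one phenol, and it keeps C2′ away from enolisable and electron-rich neighbours.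

Key step: step 9

Assumption: the sense of induction of the iridium catalyst in step 3 is to be settled in a trial run, and the ligand antipode that leads to the R amine, written here as (S,S), is carried forward.

## Route

Step 1
Reactants: 1 3,5-difluoroanisole (1,3-difluoro-5-methoxybenzene); 2 tert-butyl 2-oxopiperidine-1-carboxylate
Product: 4 tert-butyl N-[5-(2,6-difluoro-4-methoxyphenyl)-5-oxopentyl]carbamate, via (2,6-difluoro-4-methoxyphenyl)lithium 3 (not isolated)
Conditions: n-BuLi, THF, −78 °C; then 2, −78 → −40 °C; aq. NH4Cl
Reagents that add atoms: none
Why: Directed ortho-metalation: fluorine is the strongest acidifying group on the ring, so n-BuLi removes the proton flanked by both fluorines and not one beside the methoxy group. The aryllithium adds once to the activated lactam carbonyl of the N-Boc lactam, and the adduct releases the ring-opened ketone only on work-up; holding −78 °C prevents loss of LiF to an aryne.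

Step 2
Reactants: 4 tert-butyl N-[5-(2,6-difluoro-4-methoxyphenyl)-5-oxopentyl]carbamate
Product: 6 6-(2,6-difluoro-4-methoxyphenyl)-2,3,4,5-tetrahydropyridine, via 5-amino-1-(2,6-difluoro-4-methoxyphenyl)pentan-1-one 5 (not isolated)
Conditions: CF3CO2H/CH2Cl2 (1:3), 0 °C → rt; concentrate; 2 M aq. NaOH, CH2Cl2, rt
Reagents that add atoms: none
Why: Acidolysis of the tert-butyl carbamate frees the primary amine, which on neutralisation adds to the ketone (6-exo-trig) and loses water to give the cyclic imine. The two ortho fluorines raise the electrophilicity of the carbonyl group, and this deprotection–cyclisation is standard for 2-aryl cyclic imines.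

Step 3
Reactants: 6 6-(2,6-difluoro-4-methoxyphenyl)-2,3,4,5-tetrahydropyridine
Product: 7 (2R)-2-(2,6-difluoro-4-methoxyphenyl)piperidine
Conditions: [Ir(cod)Cl]2 (1 mol %), (S,S)-f-Binaphane (2.2 mol %), I2 (5 mol %), H2 (50 bar), CH2Cl2, rt
Reagents that add atoms: none
Why: Iridium–bisphosphine catalysed asymmetric hydrogenation of 2-aryl cyclic ketimines is an established way to 2-arylpiperidines and 2-arylpyrrolidines. The C=N geometry is fixed by the ring, so the chiral ligand alone distinguishes the two faces and delivers hydrogen to C2 to set the R centre (catalyst control).

Step 4
Reactants: 7 (2R)-2-(2,6-difluoro-4-methoxyphenyl)piperidine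
Product: 8 (2R)-2-(2,6-difluoro-4-methoxyphenyl)-1-methylpiperidine
Conditions: 37% aq. CH2O, NaBH(OAc)3, ClCH2CH2Cl, rt
Reagents that add atoms: formaldehyde, C=O
Why: Reductive amination: the secondary amine and formaldehyde give an iminium ion that NaBH(OAc)3 reduces faster than the aldehyde. Quaternisation is not possible and the stereocentre is not involved.

Step 5
Reactants: 8 (2R)-2-(2,6-difluoro-4-methoxyphenyl)-1-methylpiperidine
Product: 10 1-{2,4-difluoro-6-methoxy-3-[(2R)-1-methylpiperidin-2-yl]phenyl}ethan-1-one, via {2,4-difluoro-6-methoxy-3-[(2R)-1-methylpiperidin-2-yl]phenyl}lithium 9 (not isolated)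
Conditions: n-BuLi, THF, −78 °C; then MeC(O)N(OMe)Me, −78 → −20 °C; aq. NH4Cl
Reagents that add atoms: N-methoxy-N-methylacetamide, CC(=O)N(C)OC
Why: Directed ortho-metalation with a single possible outcome, since the two remaining ring hydrogens are equivalent and each lies between fluorine and methoxy. The aryllithium adds to the Weinreb amide to give a chelated tetrahedral adduct that releases the methyl ketone only on work-up, so no tertiary alcohol forms; the benzylic C2′–H is far less acidic than the ring C–H and stays untouched.

Step 6
Reactants: 10 1-{2,4-difluoro-6-methoxy-3-[(2R)-1-methylpiperidin-2-yl]phenyl}ethan-1-one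
Product: 11 1-{2,4-difluoro-6-hydroxy-3-[(2R)-1-methylpiperidin-2-yl]phenyl}ethan-1-one
Conditions: BBr3 (3 equiv), CH2Cl2, −78 → 0 °C; H2O, aq. NaHCO3
Reagents that add atoms: none
Why: Lewis-acid cleavage of an aryl methyl ether: boron binds the ether oxygen, helped by chelation to the ortho acetyl group, and bromide attacks the methyl carbon. One equivalent of BBr3 is held by the amine, hence the excess, and the low temperature keeps the para-hydroxybenzylic C–N bond from ionising.

Step 7
Reactants: 11 1-{2,4-difluoro-6-hydroxy-3-[(2R)-1-methylpiperidin-2-yl]phenyl}ethan-1-one; 12 benzoyl chloride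
Product: 14 1-{2,4-difluoro-6-hydroxy-3-[(2R)-1-methylpiperidin-2-yl]phenyl}-3-phenylpropane-1,3-dione, via dilithium phenoxide enolate 13 (not isolated)
Conditions: LiN(SiMe3)2 (3.3 equiv), THF, −78 → −10 °C; then 12, −78 → 0 °C; aq. NH4Cl
Reagents that add atoms: none
Why: Crossed Claisen-type C-acylation of the phenoxide–enolate dianion by the acid chloride, the one-flask variant of the Baker–Venkataraman sequence. The third equivalent of base deprotonates the 1,3-diketone as it forms and prevents a second acylation; if the phenoxide oxygen is acylated instead, base-induced acyl transfer leads to the same diketone.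

Step 8
Reactants: 14 1-{2,4-difluoro-6-hydroxy-3-[(2R)-1-methylpiperidin-2-yl]phenyl}-3-phenylpropane-1,3-dione
Product: 15 5,7-difluoro-6-[(2R)-1-methylpiperidin-2-yl]-2-phenyl-4H-chromen-4-one
Conditions: H2SO4 (2 equiv), AcOH, 80 °C; aq. NaHCO3
Reagents that add atoms: none
Why: Acid-catalysed cyclodehydration of a 1-(2-hydroxyphenyl)-1,3-diketone: the single phenol adds to the benzoyl carbonyl (6-exo-trig) and the hemiketal loses water to give the γ-pyranone. Ring A carries only one oxygen, so only one flavone can form, and the C–F bonds are inert to acid.

Step 9
Reactants: 15 5,7-difluoro-6-[(2R)-1-methylpiperidin-2-yl]-2-phenyl-4H-chromen-4-one; 16 4-methoxybenzyl alcohol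
Product: 18 5,7-bis[(4-methoxybenzyl)oxy]-6-[(2R)-1-methylpiperidin-2-yl]-2-phenyl-4H-chromen-4-one, via 5-fluoro-7-[(4-methoxybenzyl)oxy]-6-[(2R)-1-methylpiperidin-2-yl]-2-phenyl-4H-chromen-4-one 17 (not isolated)
Conditions: 16 (3.3 equiv), NaH (3.2 equiv), THF–DMF, 0 °C; then 15, 0 → 50 °C
Reagents that add atoms: none
Why: Nucleophilic aromatic substitution by addition–elimination; the closest known reaction type is the displacement of fluoride by alkoxides at positions ortho and para to C4a in fluorinated chromones and flavones. Sodium 4-methoxybenzyl oxide, made in the flask from 16 and NaH, adds first at C7; the negative charge of the Meisenheimer anion runs through C4a into the C4 carbonyl oxygen, and loss of fluoride gives 17. The second alkoxide adds at C5, where the sodium ion can bridge the incoming oxygen and the C4 oxygen, and the same sequence gives 18; if C5 reacts before C7 the end product is the same. No ring is closed and no stereocentre is formed; C2′ is not deprotonated by an alkoxide because a carbanion there would not be conjugated with the carbonyl group. The selectivity needed is attack at C5 and C7 in preference to conjugate addition at C2 of the pyranone: both C–F carbons are activated by the carbonyl group and by the other, meta-placed substituent, whereas addition at C2 is reversible and has no leaving group. The first oxygen enters as an ether, not a phenoxide, and stands meta to the remaining fluoride, so it does not switch off the second substitution; excess alkoxide and gentle warming are meant to overcome the shielding by the C6 substituent. Strictly dry conditions keep out hydroxide, which would give a phenoxide that stops the sequence and could open ring C.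

Step 10
Reactants: 18 5,7-bis[(4-methoxybenzyl)oxy]-6-[(2R)-1-methylpiperidin-2-yl]-2-phenyl-4H-chromen-4-one
Product: 19 5,7-dihydroxy-6-[(2R)-1-methylpiperidin-2-yl]-2-phenyl-4H-chromen-4-one (CNP0277667.1)
Conditions: CF3CO2H/CH2Cl2 (1:4), anisole (10 equiv), 0 °C → rt; aq. NaHCO3 to pH 7–8
Reagents that add atoms: none
Why: Acidolysis of the two 4-methoxybenzyl aryl ethers gives the stabilised 4-methoxybenzyl cation, which anisole traps by Friedel–Crafts alkylation before it can attack C8 of the now electron-rich ring A. The amine is protonated throughout, and a short exposure at or below room temperature is meant to avoid ionisation of the C2′–N bond through an ortho-quinone methide.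

## Compound list

1 | 3,5-difluoroanisole | COc1cc(F)cc(F)c1 | starting material
2 | tert-butyl 2-oxopiperidine-1-carboxylate | O=C1CCCCN1C(=O)OC(C)(C)C | starting material
3 | (2,6-difluoro-4-methoxyphenyl)lithium | COc1cc(F)c([Li])c(F)c1 | intermediate
4 | tert-butyl N-[5-(2,6-difluoro-4-methoxyphenyl)-5-oxopentyl]carbamate | COc1cc(F)c(C(=O)CCCCNC(=O)OC(C)(C)C)c(F)c1 | intermediate
5 | 5-amino-1-(2,6-difluoro-4-methoxyphenyl)pentan-1-one (present as its trifluoroacetate salt) | COc1cc(F)c(C(=O)CCCCN)c(F)c1 | intermediate
6 | 6-(2,6-difluoro-4-methoxyphenyl)-2,3,4,5-tetrahydropyridine | COc1cc(F)c(C2=NCCCC2)c(F)c1 | intermediate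
7 | (2R)-2-(2,6-difluoro-4-methoxyphenyl)piperidine | N1CCCC[C@@H]1c1c(F)cc(OC)cc1F | intermediate
8 | (2R)-2-(2,6-difluoro-4-methoxyphenyl)-1-methylpiperidine | CN1CCCC[C@@H]1c1c(F)cc(OC)cc1F | intermediate
9 | {2,4-difluoro-6-methoxy-3-[(2R)-1-methylpiperidin-2-yl]phenyl}lithium | CN1CCCC[C@@H]1c1c(F)cc(OC)c([Li])c1F | intermediate
10 | 1-{2,4-difluoro-6-methoxy-3-[(2R)-1-methylpiperidin-2-yl]phenyl}ethan-1-one | CN1CCCC[C@@H]1c1c(F)cc(OC)c(C(C)=O)c1F | intermediate
11 | 1-{2,4-difluoro-6-hydroxy-3-[(2R)-1-methylpiperidin-2-yl]phenyl}ethan-1-one | CN1CCCC[C@@H]1c1c(F)cc(O)c(C(C)=O)c1F | intermediate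
12 | benzoyl chloride | O=C(Cl)c1ccccc1 | starting material
13 | dilithium 3,5-difluoro-4-[(2R)-1-methylpiperidin-2-yl]-2-(1-oxidoethenyl)phenolate | CN1CCCC[C@@H]1c1c(F)cc(O[Li])c(C(=C)O[Li])c1F | intermediate
14 | 1-{2,4-difluoro-6-hydroxy-3-[(2R)-1-methylpiperidin-2-yl]phenyl}-3-phenylpropane-1,3-dione | CN1CCCC[C@@H]1c1c(F)cc(O)c(C(=O)CC(=O)c2ccccc2)c1F | intermediate
15 | 5,7-difluoro-6-[(2R)-1-methylpiperidin-2-yl]-2-phenyl-4H-chromen-4-one | CN1CCCC[C@@H]1c1c(F)cc2oc(-c3ccccc3)cc(=O)c2c1F | intermediate
16 | 4-methoxybenzyl alcohol | COc1ccc(CO)cc1 | starting material
17 | 5-fluoro-7-[(4-methoxybenzyl)oxy]-6-[(2R)-1-methylpiperidin-2-yl]-2-phenyl-4H-chromen-4-one | CN1CCCC[C@@H]1c1c(OCc2ccc(OC)cc2)cc2oc(-c3ccccc3)cc(=O)c2c1F | intermediate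
18 | 5,7-bis[(4-methoxybenzyl)oxy]-6-[(2R)-1-methylpiperidin-2-yl]-2-phenyl-4H-chromen-4-one | CN1CCCC[C@@H]1c1c(OCc2ccc(OC)cc2)cc2oc(-c3ccccc3)cc(=O)c2c1OCc1ccc(OC)cc1 | intermediate
19 | 5,7-dihydroxy-6-[(2R)-1-methylpiperidin-2-yl]-2-phenyl-4H-chromen-4-one (CNP0277667.1) | CN1CCCC[C@@H]1c1c(O)cc2oc(-c3ccccc3)cc(=O)c2c1O | target

## Step count and least certain steps

Total: 10 steps. Longest linear sequence: 10 steps (1 → 19); the route is linear, with 2, 12 and 16 entering as purchased reagents.

**Step 9 (key step).** The second substitution may stall at the stage of 17, because the remaining C5–F bond is shielded by the C6 substituent and the peri carbonyl group and the ring is by then less electron-poor. Alkoxide may also add at C2 and open the pyranone, or traces of hydroxide may give a phenoxide that ends the sequence. Fallback: from 15, the smallest alkoxide replaces the benzylic one. NaOMe in MeOH–DMF with warming should give 5,7-dimethoxy-6-[(2R)-1-methylpiperidin-2-yl]-2-phenyl-4H-chromen-4-one F1. BBr3 in CH2Cl2 (−78 °C → rt) would then cleave both methyl ethers, the C5 ether with chelation help from the C4 carbonyl, and the sequence comes back to the route at 19 without passing through 18. The price is a Lewis acid in contact with the free phenols beside C2′, which is why this is the reserve and not the plan.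

**Step 3.** Facial selectivity may be low or turnover slow, since both ortho positions of the aryl group are substituted and the basic product can bind iridium. Fallback: from 6, reduction with NaBH4 in MeOH gives racemic 2-(2,6-difluoro-4-methoxyphenyl)piperidine F2. Crystallisation with di-p-toluoyltartaric acid (whichever enantiomer lets the R amine crystallise) gives the salt (2R)-2-(2,6-difluoro-4-methoxyphenyl)piperidinium hydrogen 2,3-bis(4-methylbenzoyloxy)butanedioate F3, from which aq. NaOH frees 7. The same salt formation can also serve to raise the enantiomeric purity of 7 made by hydrogenation.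

**Step 5.** Aryllithium 9 may lose lithium fluoride to an aryne if the temperature rises, or the hindered aryllithium may take a proton from the amide in place of adding to it, which returns 8. Fallback: from 8, electrophilic bromination (N-bromosuccinimide in CF3CO2H, amine protonated) at one of the two equivalent positions ortho to the methoxy group gives (2R)-2-(3-bromo-2,6-difluoro-4-methoxyphenyl)-1-methylpiperidine F4. Stille coupling with tributyl(1-ethoxyvinyl)stannane (Pd(PPh3)4, toluene, 100 °C) gives (2R)-2-[3-(1-ethoxyethenyl)-2,6-difluoro-4-methoxyphenyl]-1-methylpiperidine F5, and dilute aq. HCl hydrolyses the enol ether to 10.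

**Step 7.** Acylation may occur on the phenoxide oxygen or twice on carbon. If the basic mixture is warmed, the enolate oxygen of the diketone may displace the ortho fluoride and close a regioisomeric chromone. Fallback: from 11, the classical two-stage Baker–Venkataraman sequence. Benzoyl chloride 12 in pyridine gives 2-acetyl-3,5-difluoro-4-[(2R)-1-methylpiperidin-2-yl]phenyl benzoate F6, and KOt-Bu in THF at 0 °C moves the benzoyl group from oxygen to the enolate carbon through a six-membered transition state, which gives 14.

**Step 10.** Ring A may be alkylated at C8 by the 4-methoxybenzyl cation if trapping is slow, or C2′ may partly racemise by reversible ionisation of the C2′–N bond once both flanking phenols are free in acid. Fallback: from 18, hydrogenolysis (H2, 1 bar, Pd on carbon, EtOAc–MeOH, rt) removes both benzylic ethers under neutral conditions and gives 19 directly. The tertiary benzylic amine at a di-ortho-substituted carbon and the C2–C3 double bond of the flavone are expected to react more slowly than the ethers. This fallback makes no new compound (entry F0).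

## Further compounds

F1 | step 9 | 5,7-dimethoxy-6-[(2R)-1-methylpiperidin-2-yl]-2-phenyl-4H-chromen-4-one | CN1CCCC[C@@H]1c1c(OC)cc2oc(-c3ccccc3)cc(=O)c2c1OC
F2 | step 3 | racemic 2-(2,6-difluoro-4-methoxyphenyl)piperidine | N1CCCCC1c1c(F)cc(OC)cc1F
F3 | step 3 | (2R)-2-(2,6-difluoro-4-methoxyphenyl)piperidinium hydrogen 2,3-bis(4-methylbenzoyloxy)butanedioate (one enantiomer of the acid, its configuration not encoded in the SMILES) | N1CCCC[C@@H]1c1c(F)cc(OC)cc1F.OC(=O)C(OC(=O)c1ccc(C)cc1)C(OC(=O)c1ccc(C)cc1)C(=O)O
F4 | step 5 | (2R)-2-(3-bromo-2,6-difluoro-4-methoxyphenyl)-1-methylpiperidine | CN1CCCC[C@@H]1c1c(F)cc(OC)c(Br)c1F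
F5 | step 5 | (2R)-2-[3-(1-ethoxyethenyl)-2,6-difluoro-4-methoxyphenyl]-1-methylpiperidine | CN1CCCC[C@@H]1c1c(F)cc(OC)c(C(=C)OCC)c1F
F6 | step 7 | 2-acetyl-3,5-difluoro-4-[(2R)-1-methylpiperidin-2-yl]phenyl benzoate | CN1CCCC[C@@H]1c1c(F)cc(OC(=O)c2ccccc2)c(C(C)=O)c1F
F0 | step 10 | none | none
A1 | alternative 1 | 5-[4-(benzyloxy)-2,6-dimethoxyphenyl]-5-oxopentanoic acid | OC(=O)CCCC(=O)c1c(OC)cc(OCc2ccccc2)cc1OC
A2 | alternative 1 | (2S)-2-amino-2-phenylethan-1-ol ((S)-phenylglycinol) | N[C@H](CO)c1ccccc1
A3 | alternative 1 | (3S,8aS)-8a-[4-(benzyloxy)-2,6-dimethoxyphenyl]-3-phenylhexahydro-5H-[1,3]oxazolo[3,2-a]pyridin-5-one | O=C1CCC[C@@]2(c3c(OC)cc(OCc4ccccc4)cc3OC)OC[C@H](c3ccccc3)N12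
A4 | alternative 2 | 4-(benzyloxy)-2,6-dimethoxybenzonitrile | N#Cc1c(OC)cc(OCc2ccccc2)cc1OC
A5 | alternative 2 | acetylene | C#C
A6 | alternative 2 | 2-[4-(benzyloxy)-2,6-dimethoxyphenyl]pyridine | COc1cc(OCc2ccccc2)cc(OC)c1-c1ccccn1
A7 | alternative 3 | methyl 4-[(2R)-1-(tert-butoxycarbonyl)piperidin-2-yl]-3,5,7,9-tetraoxo-9-phenylnonanoate (unmasked form) | CC(C)(C)OC(=O)N1CCCC[C@@H]1C(C(=O)CC(=O)OC)C(=O)CC(=O)CC(=O)c1ccccc1
A8 | alternative 3 | tert-butyl (2R)-2-[2,4,6-trihydroxy-3-(3-oxo-3-phenylpropanoyl)phenyl]piperidine-1-carboxylate | CC(C)(C)OC(=O)N1CCCC[C@@H]1c1c(O)cc(O)c(C(=O)CC(=O)c2ccccc2)c1O
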